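## Retrosynthetic overview

1. The last disconnections are the nine O-alkyl groups (BBr3) and the d2–O–aryl bond (Ullmann coupling), leading back to pentacyclic phenol 24.
2. The route rests on ring D, the outer benzene ring on the furan. Its two furan carbons (d1 on the furan oxygen, d6 on ring B) are flanked by the para oxygen-bearing carbons d2 and d5, with a third oxygen at d3. Ring D is therefore opened to a 4-(benzofuran-2-yl)-3-isopropoxy-4-(methoxymethoxy)cyclobutenone 21, whose ketene carbon closes onto benzofuran C-3.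
3. Cyclobutenone 21 comes from the 2-lithiobenzofuran (from 2-bromobenzofuran 15) and isopropyl semisquarate 18 (from diisopropyl squarate), with the alkoxide capped as its MOM ether.
4. Furan ring C comes from salicylaldehyde 13 (dibromo-olefination, copper O-vinylation). The dioxin comes from SNAr of ring-A phenol 7 on fluoroaldehyde 9 (a5–O–b6), then intramolecular Ullmann closure (a6–O–b1).
5. Ring order: dioxin, then furan C, then ring D. Phenol 7 comes from 2-hydroxy-4,6-dimethoxybenzaldehyde (iodination, MOM, Ullmann with 3,5-dimethoxyphenol, Dakin).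

Key step: step 14

**Remarks**

- Lettering: ring A is the dioxin benzene with the pendant aryloxy group (a1 aryloxy, a2 and a4 OMe, a3 H, a5 and a6 dioxin carbons). Ring B is the central benzene (b1 and b6 dioxin carbons, joined as a6–O–b1 and a5–O–b6; b2 OMe; b3 H; b4 furan oxygen; b5 furan carbon). Ring C is the furan. Ring D is the outer benzene (d1 on the furan oxygen, d2, d3, d4 H, d5, d6 on b5).
- Assumption: 2-fluoro-4,6-dimethoxybenzaldehyde (8) is bought; it is otherwise one Vilsmeier–Haack formylation away from 1-fluoro-3,5-dimethoxybenzene.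

## Route

**Step 1**
Reactants: 1 2-hydroxy-4,6-dimethoxybenzaldehyde
Product: 2 2-hydroxy-3-iodo-4,6-dimethoxybenzaldehyde
Conditions: NIS, TFA (cat.), MeCN, 0 °C to rt
Reagents that add atoms: N-iodosuccinimide, O=C1CCC(=O)N1I
Why: Electrophilic aromatic iodination; the free chelated hydroxyl directs to its ortho carbon C-3, which is also para to the 6-methoxy group and less crowded than C-5 between two methoxy groups.

**Step 2**
Reactants: 2 2-hydroxy-3-iodo-4,6-dimethoxybenzaldehyde
Product: 3 3-iodo-4,6-dimethoxy-2-(methoxymethoxy)benzaldehyde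
Conditions: NaH, MOMCl, DMF, 0 °C to rt
Reagents that add atoms: chloromethyl methyl ether (MOMCl), COCCl
Why: Williamson-type O-alkylation (MOM protection); the hydrogen-bonded phenol needs full deprotonation, and the acetal masks the oxygen that later becomes dioxin oxygen a6.

**Step 3**
Reactants: 3 3-iodo-4,6-dimethoxy-2-(methoxymethoxy)benzaldehyde; 4 3,5-dimethoxyphenol
Product: 5 3-(3,5-dimethoxyphenoxy)-4,6-dimethoxy-2-(methoxymethoxy)benzaldehyde
Conditions: CuI (10 mol %), picolinic acid (20 mol %), K3PO4, DMSO, 90 °C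
Reagents that add atoms: none
Why: Ullmann diaryl ether synthesis; the picolinic acid/CuI system tolerates doubly ortho-substituted aryl iodides, and the phenol partner is unhindered and electron-rich.

**Step 4**
Reactants: 5 3-(3,5-dimethoxyphenoxy)-4,6-dimethoxy-2-(methoxymethoxy)benzaldehyde
Product: 7 3-(3,5-dimethoxyphenoxy)-4,6-dimethoxy-2-(methoxymethoxy)phenol, via aryl formate 6 (not isolated)
Conditions: mCPBA, NaHCO3, CH2Cl2, 0 °C to rt; then K2CO3 (cat.), MeOH, rt
Reagents that add atoms: 3-chloroperbenzoic acid (mCPBA), OOC(=O)c1cccc(Cl)c1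
Why: Dakin-type oxidation (Baeyer–Villiger migration of the electron-rich aryl group, then methanolysis of the formate) turns the formyl carbon into the free hydroxyl a5 while a6 stays masked.

**Step 5**
Reactants: 8 2-fluoro-4,6-dimethoxybenzaldehyde
Product: 9 3-bromo-2-fluoro-4,6-dimethoxybenzaldehyde
Conditions: NBS, MeCN, 0 °C to rt
Reagents that add atoms: N-bromosuccinimide, O=C1CCC(=O)N1Br
Why: Electrophilic aromatic bromination; C-3 is para to the 6-methoxy and ortho to the 4-methoxy group, whereas C-5 lies between two methoxy groups and is the more hindered site.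

**Step 6**
Reactants: 7 3-(3,5-dimethoxyphenoxy)-4,6-dimethoxy-2-(methoxymethoxy)phenol; 9 3-bromo-2-fluoro-4,6-dimethoxybenzaldehyde
Product: 10 3-bromo-2-[3-(3,5-dimethoxyphenoxy)-4,6-dimethoxy-2-(methoxymethoxy)phenoxy]-4,6-dimethoxybenzaldehyde
Conditions: Cs2CO3, DMF, 90 °C
Reagents that add atoms: none
Why: Nucleophilic aromatic substitution (SNAr) of the fluoride ortho to the formyl group by the only free phenoxide, which fixes the a5–O–b6 bond; bromide is not displaced.

**Step 7**
Reactants: 10 3-bromo-2-[3-(3,5-dimethoxyphenoxy)-4,6-dimethoxy-2-(methoxymethoxy)phenoxy]-4,6-dimethoxybenzaldehyde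
Product: 11 3-bromo-2-[3-(3,5-dimethoxyphenoxy)-2-hydroxy-4,6-dimethoxyphenoxy]-4,6-dimethoxybenzaldehyde
Conditions: HCl (1 M in MeOH), THF, 40 °C; aqueous work-up
Reagents that add atoms: none
Why: Acid-catalysed acetal exchange removes the MOM group; methanol traps the methoxymethyl cation as dimethoxymethane so the electron-rich rings are not alkylated, and any dimethyl acetal of the aldehyde reverts on aqueous work-up.

**Step 8**
Reactants: 11 3-bromo-2-[3-(3,5-dimethoxyphenoxy)-2-hydroxy-4,6-dimethoxyphenoxy]-4,6-dimethoxybenzaldehyde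
Product: 12 6-(3,5-dimethoxyphenoxy)-2,4,7,9-tetramethoxydibenzo[b,e][1,4]dioxine-1-carbaldehyde
Conditions: CuI (20 mol %), N,N-dimethylglycine (40 mol %), Cs2CO3, 1,4-dioxane, 100 °C
Reagents that add atoms: none
Why: Intramolecular Ullmann etherification closes the six-membered dioxin ring (a6–O–b1); the low-polarity solvent keeps uncatalysed aryl migration slow relative to the copper-mediated closure.

**Step 9**
Reactants: 12 6-(3,5-dimethoxyphenoxy)-2,4,7,9-tetramethoxydibenzo[b,e][1,4]dioxine-1-carbaldehyde
Product: 13 6-(3,5-dimethoxyphenoxy)-2-hydroxy-4,7,9-trimethoxydibenzo[b,e][1,4]dioxine-1-carbaldehyde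
Conditions: BCl3 (1.5 equiv), CH2Cl2, −78 to 0 °C; then H2O
Reagents that add atoms: none
Why: Chelation-controlled ether cleavage; BCl3 bound to the formyl oxygen removes only the methyl group ortho to the aldehyde (b4), since the other ortho position is the dioxin oxygen and no other methoxy group has a carbonyl neighbour.

**Step 10**
Reactants: 13 6-(3,5-dimethoxyphenoxy)-2-hydroxy-4,7,9-trimethoxydibenzo[b,e][1,4]dioxine-1-carbaldehyde
Product: 14 1-(2,2-dibromoethenyl)-6-(3,5-dimethoxyphenoxy)-4,7,9-trimethoxydibenzo[b,e][1,4]dioxin-2-ol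
Conditions: CBr4, PPh3, Et3N, CH2Cl2, 0 °C
Reagents that add atoms: tetrabromomethane, BrC(Br)(Br)Br
Why: Ramirez dibromo-olefination (first stage of the Corey–Fuchs sequence) of the aldehyde; the non-basic ylide tolerates the free phenol.

**Step 11**
Reactants: 14 1-(2,2-dibromoethenyl)-6-(3,5-dimethoxyphenoxy)-4,7,9-trimethoxydibenzo[b,e][1,4]dioxin-2-ol
Product: 15 2-bromobenzofuran fused on ring B of the dibenzodioxin (furan oxygen on b4 and furan CH carbon on b5 and Br on the furan carbon next to oxygen; a1 3,5-dimethoxyphenoxy; OMe at a2 a4 b2)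
Conditions: CuI (5 mol %), K3PO4, THF, 80 °C
Reagents that add atoms: none
Why: Copper-catalysed intramolecular O-vinylation (Ullmann-type) of the gem-dibromoalkene keeps one bromine and gives the 2-bromobenzofuran; the furan regiochemistry is fixed by the position of the former formyl group.

**Step 12**
Reactants: 16 diisopropyl squarate
Product: 18 3-isopropoxycyclobut-3-ene-1,2-dione, via hydroxycyclobutenone 17 (not isolated)
Conditions: LiAlH(OtBu)3, THF, −78 to 0 °C; then conc. HCl, CH2Cl2, rt
Reagents that add atoms: water, O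
Why: Hydride 1,2-reduction of one squarate carbonyl, then acid-promoted allylic transposition with hydrolysis of the vinylogous ester (loss of isopropanol) gives the semisquarate.

**Step 13**
Reactants: 15 2-bromobenzofuran fused on ring B of the dibenzodioxin; 18 3-isopropoxycyclobut-3-ene-1,2-dione
Product: 21 racemic 4-(benzofuran-2-yl)-3-isopropoxy-4-(methoxymethoxy)cyclobut-2-en-1-one carried on the dibenzodioxin, via lithiobenzofuran 19 (not isolated), via lithium alkoxide 20 (not isolated)
Conditions: n-BuLi, THF, −78 °C; cannulate into 18, THF, −78 °C; then MOMCl, −78 to 0 °C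
Reagents that add atoms: chloromethyl methyl ether (MOMCl), COCCl
Why: Bromine–lithium exchange at −78 °C outruns ortho-lithiation of the methoxyarenes, the 2-lithiobenzofuran adds 1,2 to the ketone carbonyl of 18 (the one on the isopropoxy-bearing carbon, the other being a vinylogous ester), and the lithium alkoxide is O-alkylated by MOMCl; the new quaternary carbon forms racemic and loses its stereogenicity in step 14.

**Step 14**
Reactants: 21 racemic 4-(benzofuran-2-yl)-3-isopropoxy-4-(methoxymethoxy)cyclobut-2-en-1-one carried on the dibenzodioxin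
Product: 24 pentacyclic phenol (ring D: d2 OMOM; d3 O-isopropyl; d5 OH), via dienylketene 22 (not isolated), via cyclohexadienone 23 (not isolated)
Conditions: toluene (degassed, 0.01 M), 110 °C, argon
Reagents that add atoms: none
Why: Heating opens the cyclobutenone by a thermal conrotatory 4π electrocyclic ring opening in which the MOM-oxy donor on C-4 turns outward and the benzofuranyl group inward, giving the (Z)-dienylketene 22. Ring D then closes by a thermal disrotatory 6π electrocyclization in which the ketene carbon bonds to benzofuran C-3, giving dienone 23, which enolizes to phenol 24. The closest known reaction type is the Moore ring expansion of 4-aryl- and 4-heteroaryl-4-oxycyclobutenones to annulated hydroquinone monoethers. The quaternary stereocenter of 21 becomes sp2 and the transient sp3 carbon of 23 is lost on aromatization, so no stereocenter needs control. The only selectivity needed is torquoselectivity, which the outward preference of the oxygen substituent secures. The placement of OMOM at d2, isopropoxy at d3 and the free hydroxyl at d5 follows from the regiochemistry of step 13.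

**Step 15**
Reactants: 24 pentacyclic phenol (ring D: d2 OMOM; d3 O-isopropyl; d5 OH)
Product: 25 pentacyclic methyl ether (ring D: d2 OMOM; d3 O-isopropyl; d5 OMe)
Conditions: MeI, K2CO3, acetone, 50 °C
Reagents that add atoms: iodomethane, CI
Why: Williamson methylation caps the new phenol so that only the d2 oxygen is free after MOM removal.

**Step 16**
Reactants: 25 pentacyclic methyl ether (ring D: d2 OMOM; d3 O-isopropyl; d5 OMe)
Product: 26 pentacyclic d2 phenol (ring D: d2 OH; d3 O-isopropyl; d5 OMe)
Conditions: HCl (1 M in MeOH), THF, 40 °C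
Reagents that add atoms: none
Why: Acid-catalysed acetal cleavage removes the MOM group; methyl, isopropyl and diaryl ethers are inert, and methanol scavenges the methoxymethyl cation.

**Step 17**
Reactants: 26 pentacyclic d2 phenol (ring D: d2 OH; d3 O-isopropyl; d5 OMe); 27 1-iodo-3,5-dimethoxybenzene
Product: 28 fully O-alkylated phlorofucofuroeckol A (eight methyl ethers and the d3 isopropyl ether)
Conditions: CuI (20 mol %), picolinic acid (40 mol %), K3PO4, DMSO, 90 °C
Reagents that add atoms: none
Why: Ullmann diaryl ether synthesis; these conditions couple doubly ortho-substituted phenols with unhindered aryl iodides.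

**Step 18**
Reactants: 28 fully O-alkylated phlorofucofuroeckol A
Product: 29 phlorofucofuroeckol A
Conditions: BBr3 (excess), CH2Cl2, −78 °C to rt; then H2O; work-up under argon
Reagents that add atoms: none
Why: Lewis-acid cleavage of alkyl aryl ethers by BBr3 removes the eight methyl groups and the isopropyl group, while the diaryl ether, dioxin and furan C–O bonds are not cleaved.

## Compound list

1 | 2-hydroxy-4,6-dimethoxybenzaldehyde | O=Cc1c(O)cc(OC)cc1OC | starting material
2 | 2-hydroxy-3-iodo-4,6-dimethoxybenzaldehyde | O=Cc1c(O)c(I)c(OC)cc1OC | intermediate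
3 | 3-iodo-4,6-dimethoxy-2-(methoxymethoxy)benzaldehyde | O=Cc1c(OCOC)c(I)c(OC)cc1OC | intermediate
4 | 3,5-dimethoxyphenol | COc1cc(O)cc(OC)c1 | starting material
5 | 3-(3,5-dimethoxyphenoxy)-4,6-dimethoxy-2-(methoxymethoxy)benzaldehyde | O=Cc1c(OCOC)c(Oc2cc(OC)cc(OC)c2)c(OC)cc1OC | intermediate
6 | 3-(3,5-dimethoxyphenoxy)-4,6-dimethoxy-2-(methoxymethoxy)phenyl formate | O=COc1c(OCOC)c(Oc2cc(OC)cc(OC)c2)c(OC)cc1OC | intermediate
7 | 3-(3,5-dimethoxyphenoxy)-4,6-dimethoxy-2-(methoxymethoxy)phenol | Oc1c(OCOC)c(Oc2cc(OC)cc(OC)c2)c(OC)cc1OC | intermediate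
8 | 2-fluoro-4,6-dimethoxybenzaldehyde | O=Cc1c(F)cc(OC)cc1OC | starting material
9 | 3-bromo-2-fluoro-4,6-dimethoxybenzaldehyde | O=Cc1c(F)c(Br)c(OC)cc1OC | intermediate
10 | 3-bromo-2-[3-(3,5-dimethoxyphenoxy)-4,6-dimethoxy-2-(methoxymethoxy)phenoxy]-4,6-dimethoxybenzaldehyde | O=Cc1c(Oc2c(OCOC)c(Oc3cc(OC)cc(OC)c3)c(OC)cc2OC)c(Br)c(OC)cc1OC | intermediate
11 | 3-bromo-2-[3-(3,5-dimethoxyphenoxy)-2-hydroxy-4,6-dimethoxyphenoxy]-4,6-dimethoxybenzaldehyde | O=Cc1c(Oc2c(O)c(Oc3cc(OC)cc(OC)c3)c(OC)cc2OC)c(Br)c(OC)cc1OC | intermediate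
12 | 6-(3,5-dimethoxyphenoxy)-2,4,7,9-tetramethoxydibenzo[b,e][1,4]dioxine-1-carbaldehyde | O=Cc1c2Oc3c(OC)cc(OC)c(Oc4cc(OC)cc(OC)c4)c3Oc2c(OC)cc1OC | intermediate
13 | 6-(3,5-dimethoxyphenoxy)-2-hydroxy-4,7,9-trimethoxydibenzo[b,e][1,4]dioxine-1-carbaldehyde | O=Cc1c2Oc3c(OC)cc(OC)c(Oc4cc(OC)cc(OC)c4)c3Oc2c(OC)cc1O | intermediate
14 | 1-(2,2-dibromoethenyl)-6-(3,5-dimethoxyphenoxy)-4,7,9-trimethoxydibenzo[b,e][1,4]dioxin-2-ol | BrC(Br)=Cc1c2Oc3c(OC)cc(OC)c(Oc4cc(OC)cc(OC)c4)c3Oc2c(OC)cc1O | intermediate
15 | 2-bromobenzofuran fused on ring B of the dibenzodioxin (furan O on b4, furan CH carbon on b5, Br next to the furan O; a1 3,5-dimethoxyphenoxy; OMe at a2, a4, b2) | COc1cc(OC)cc(Oc2c(OC)cc(OC)c3c2Oc2c(OC)cc4oc(Br)cc4c2O3)c1 | intermediate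
16 | diisopropyl squarate (3,4-diisopropoxycyclobut-3-ene-1,2-dione) | CC(C)OC1=C(OC(C)C)C(=O)C1=O | starting material
17 | racemic 4-hydroxy-2,3-diisopropoxycyclobut-2-en-1-one | CC(C)OC1=C(OC(C)C)C(O)C1=O | intermediate
18 | 3-isopropoxycyclobut-3-ene-1,2-dione | CC(C)OC1=CC(=O)C1=O | intermediate
19 | 2-lithiobenzofuran corresponding to 15 (Li in place of Br) | COc1cc(OC)cc(Oc2c(OC)cc(OC)c3c2Oc2c(OC)cc4oc([Li])cc4c2O3)c1 | intermediate
20 | racemic lithium alkoxide of the 4-(benzofuran-2-yl)-4-hydroxy-3-isopropoxycyclobut-2-en-1-one | COc1cc(OC)cc(Oc2c(OC)cc(OC)c3c2Oc2c(OC)cc4oc(C5(O[Li])C(OC(C)C)=CC5=O)cc4c2O3)c1 | intermediate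
21 | racemic 4-(benzofuran-2-yl)-3-isopropoxy-4-(methoxymethoxy)cyclobut-2-en-1-one carried on the dibenzodioxin | COc1cc(OC)cc(Oc2c(OC)cc(OC)c3c2Oc2c(OC)cc4oc(C5(OCOC)C(OC(C)C)=CC5=O)cc4c2O3)c1 | intermediate
22 | (Z)-dienylketene: 4-(benzofuran-2-yl)-3-isopropoxy-4-(methoxymethoxy)buta-1,3-dien-1-one, benzofuranyl cis to the ketenyl carbon | COc1cc(OC)cc(Oc2c(OC)cc(OC)c3c2Oc2c(OC)cc4oc(/C(OCOC)=C(OC(C)C)\C=C=O)cc4c2O3)c1 | intermediate
23 | racemic cyclohexadienone (ring D before enolization: d5 C=O, d6 sp3 CH) | COc1cc(OC)cc(Oc2c(OC)cc(OC)c3c2Oc2c(OC)cc4OC5=C(OCOC)C(OC(C)C)=CC(=O)C5c4c2O3)c1 | intermediate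
24 | pentacyclic phenol (ring D: d2 OMOM, d3 O-isopropyl, d5 OH; a1 3,5-dimethoxyphenoxy; OMe at a2, a4, b2) | COc1cc(OC)cc(Oc2c(OC)cc(OC)c3c2Oc2c(OC)cc4oc5c(OCOC)c(OC(C)C)cc(O)c5c4c2O3)c1 | intermediate
25 | pentacyclic methyl ether (ring D: d2 OMOM, d3 O-isopropyl, d5 OMe) | COc1cc(OC)cc(Oc2c(OC)cc(OC)c3c2Oc2c(OC)cc4oc5c(OCOC)c(OC(C)C)cc(OC)c5c4c2O3)c1 | intermediate
26 | pentacyclic d2 phenol (ring D: d2 OH, d3 O-isopropyl, d5 OMe) | COc1cc(OC)cc(Oc2c(OC)cc(OC)c3c2Oc2c(OC)cc4oc5c(O)c(OC(C)C)cc(OC)c5c4c2O3)c1 | intermediate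
27 | 1-iodo-3,5-dimethoxybenzene | COc1cc(I)cc(OC)c1 | starting material
28 | fully O-alkylated phlorofucofuroeckol A (eight methyl ethers, d3 isopropyl ether) | COc1cc(OC)cc(Oc2c(OC)cc(OC)c3c2Oc2c(OC)cc4oc5c(Oc6cc(OC)cc(OC)c6)c(OC(C)C)cc(OC)c5c4c2O3)c1 | intermediate
29 | phlorofucofuroeckol A | Oc1cc(O)cc(Oc2c(O)cc(O)c3c2Oc2c(O)cc4oc5c(Oc6cc(O)cc(O)c6)c(O)cc(O)c5c4c2O3)c1 | target

## Step count and risks

Total step count: 18. Longest linear sequence: 16 (steps 1–4, 6–11, 13–18).

The three steps most likely to fail: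

**Step 14 (key step).** The methoxymethyl cap may be lost or shifted in the hot solution, since it sits on an allylic carbon flanked by an enol ether in 21 and on a vinylic oxygen in 22. Ring opening would then give mixtures of capped and uncapped, easily oxidized phenols. The fallback sets out from 15 and returns at 26. The bromine–lithium exchange and the addition to 18 are run as in step 13, but alkoxide 20 is protonated with aqueous NH4Cl to give the free racemic carbinol F1. This is the parent hydroxy variant of the Moore ring expansion. Heated in toluene under argon, F1 should open to the hydroxy-dienylketene F2, close to the dienone F3 and tautomerize to the hydroquinone F4, in which d2 and d5 are both free hydroxyls. One equivalent of MeI with K2CO3 in acetone should then methylate the d5 hydroxyl, which has a free ortho CH, in preference to the d2 hydroxyl, which is flanked by the isopropoxy group and the ring-fusion carbon. This gives 26 and by-passes 24 and 25.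

**Step 8.** Before copper closes the ring, the free a6 phenoxide may attack the formyl-activated ipso carbon b6 (Smiles rearrangement through a five-membered spiro intermediate). That would exchange the roles of the a5 and a6 oxygens and lead to the regioisomeric dioxin. The fallback sets out from 10 and returns at 13. BCl3 (3 equiv, CH2Cl2, −78 to 0 °C) removes the MOM group and the methyl ether ortho to the aldehyde in one operation, giving the diphenol aldehyde F5. Ullmann closure (CuI, N,N-dimethylglycine, Cs2CO3, dioxane) is then run on its dianion. The phenoxide ortho to the formyl group turns the aldehyde into a vinylogous carboxylate and makes ring B anionic, which should shut down ipso attack while the a6 phenoxide still couples with the C–Br bond. The product is 13 directly.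

**Step 6.** Addition of a doubly ortho-substituted phenoxide to a fluoride flanked by formyl and bromine, on a ring whose aldehyde is weakened by two methoxy donors, may be too slow, and prolonged heating in base may degrade the aldehyde. The fallback sets out from 7 and returns at 10. Commercial 2-bromo-4,6-dimethoxybenzaldehyde is brominated with NBS at C-3 (same directing effects as in step 5) to give 2,3-dibromo-4,6-dimethoxybenzaldehyde F6. An Ullmann coupling of 7 with F6 (CuI, N,N-dimethylglycine, Cs2CO3, dioxane, 90 °C) should take place at the C-2 bromide, where the neighbouring formyl oxygen directs and accelerates copper insertion. The C-3 bromide remains for step 8, and the product is 10.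

## Further compounds

F1 | step 14 | racemic 4-(benzofuran-2-yl)-4-hydroxy-3-isopropoxycyclobut-2-en-1-one carried on the dibenzodioxin | COc1cc(OC)cc(Oc2c(OC)cc(OC)c3c2Oc2c(OC)cc4oc(C5(O)C(OC(C)C)=CC5=O)cc4c2O3)c1
F2 | step 14 | (Z)-hydroxy-dienylketene (4-hydroxy analogue of 22) | COc1cc(OC)cc(Oc2c(OC)cc(OC)c3c2Oc2c(OC)cc4oc(/C(O)=C(OC(C)C)\C=C=O)cc4c2O3)c1
F3 | step 14 | racemic cyclohexadienone (d2 OH analogue of 23) | COc1cc(OC)cc(Oc2c(OC)cc(OC)c3c2Oc2c(OC)cc4OC5=C(O)C(OC(C)C)=CC(=O)C5c4c2O3)c1
F4 | step 14 | pentacyclic hydroquinone (ring D: d2 OH, d3 O-isopropyl, d5 OH) | COc1cc(OC)cc(Oc2c(OC)cc(OC)c3c2Oc2c(OC)cc4oc5c(O)c(OC(C)C)cc(O)c5c4c2O3)c1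
F5 | step 8 | 3-bromo-2-[3-(3,5-dimethoxyphenoxy)-2-hydroxy-4,6-dimethoxyphenoxy]-6-hydroxy-4-methoxybenzaldehyde | O=Cc1c(Oc2c(O)c(Oc3cc(OC)cc(OC)c3)c(OC)cc2OC)c(Br)c(OC)cc1O
F6 | step 6 | 2,3-dibromo-4,6-dimethoxybenzaldehyde | O=Cc1c(Br)c(Br)c(OC)cc1OC
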